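The leftover of the theta run's balance is the place to start: at 2.50 h the readings of target, side product, over-reacted product and starting material leave 26.6% of the starting material charged unaccounted for. Quenched substrate is the unread species that can hold it.

in all of them: starting material 48 mM
- theta: reagent in the second phase 2.5 equiv; protic impurity 49 mM; run made earlier
- Sunday's: reagent in the second phase 2.50 equiv; protic impurity 24.0 mM; time 5.0 h; volume of the second phase over the first 2.0
- Wednesday's: reagent in the second phase 2.50 equiv; protic impurity 31.0 mM; time 5.0 h; volume of the second phase over the first 2.0

theta run (percent of the starting material charged)

| time / h | target / % | side product / % | over-reacted product / % | starting material / % |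
|---|---|---|---|---|
| 0.333 | 8.9 | 0.7 | 0.1 | 82.8 |
| 0.667 | 17.0 | 2.8 | 0 | 67.4 |
| 1.00 | 25.5 | 3.0 | 2.6 | 54.1 |
| 1.33 | 30.9 | 3.6 | 2.9 | 41.8 |
| 2.00 | 42.1 | 6.0 | 5.2 | 23.0 |
| 2.50 | 48.4 | 4.6 | 6.2 | 14.2 |

(each reading ± 1 percentage point)

- percentages count the starting material that a species holds: one side product counts as two
- target is meant together with its crystals
- in the second phase: reagent in the second phase; everything else is in the first
- charges count per volume of the first phase; a concentration in a rate is the amount of a species over the volume of its own phase; every rate counts per litre of the first phase
- solid, in amounts per volume of the solution: crystals
- what was read earlier has a scatter of 1 percentage point, one standard deviation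
- steps thought possible: reagent in the reaction phase <-> reagent in the second phase; starting material + reagent in the reaction phase -> target; reagent in the reaction phase + target -> over-reacted product; starting material + target -> side product; crystals <-> target; starting material + protic impurity -> quenched substrate
- the earlier runs hold the two phases in the same ratio of volumes as the flask asked about
- no earlier run changes the charge of protic impurity; that part of a forecast is a guess

1. which of these there is most of at the end, counted by the starting material in it, Sunday's (starting material / over-reacted product / target / side product)
2. which of these there is most of at the end, counted by the starting material in it, Wednesday's (starting material / over-reacted product / target / side product)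
3. amount of the one of these that there is most of at the end, in percent of the starting material charged, Sunday's
4. amount of the one of these that there is most of at the end, in percent of the starting material charged, Wednesday's

Set over the 85.8% that had reacted and over 49 mM of protic impurity, that leftover gives a reading of 0.00633 /mM, the quench share: the part of the reacted starting material lost to quenching per mM of protic impurity. Starting material is the limiting reagent, so this reckoning takes it as reacted through by 5.0 h. The quench then takes 15.2% in Sunday's flask and 19.6% in Wednesday's, which puts Wednesday's target 4.4 percentage points lower, by one subtraction and with no stepping through time.

The forecast gives target at 62.5% for Sunday's and target at 58.5% for Wednesday's, starting likewise from the leftover: “The mass balance gap in theta gives the quench”. Its step between the flasks is 4 points, a little apart from the reckoning here.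

Sunday's flask gives target at 62.0% and Wednesday's gives target at 58.6%, both within the forecast's margin.

    reagent in the reaction phase ⇌ reagent in the second phase, rate k1*([reagent in the reaction phase] - [reagent in the second phase]/K1) per volume of the first phase (partition coefficient = 1.40, kL = 0.00630 /min)
    starting material + reagent in the reaction phase → target (k = 7.50 /M/min)
    reagent in the reaction phase + target → over-reacted product (k = 5.20 /M/min)
    starting material + target → side product (k = 0.110 /M/min)
    crystals ⇌ target, rate k5*(cs5 - [target]) while solid is left; crystals form when [target] > cs5 (solubility = 0.790 mM, k = 0.0540 /min)
    starting material + protic impurity → quenched substrate (k = 0.0810 /M/min)

Quenched substrate stands at 15.6% in Sunday's flask against the share's 15.2%, and at 19.2% in Wednesday's against 19.6%. Target leads in Sunday's flask through its low solubility together with the reading at 5.0 h and not at ten times that time: with target held soluble Sunday's ends at 16.0% target, and at 50.0 h it holds 0%. The same pair acts in Wednesday's flask, with 13.7% and 0%.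

In the neighbour flask, Sunday's with 60 mM of protic impurity, the share gives 38.0% quenched. That flask holds 31.2% quenched substrate and 47.2% target, so the share reads higher than the flask at this charge.

The data were generated by integration with made-up constants; the scatter is artificial.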